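**Plan**
1. Numbering: seven-membered ring C1 (CH–O-aroyl), C2, C3 (C(CH3)OH), C4, C5, C6, C7 (CH–iPr); five-membered ring C5, C8 (epoxide CH), C9 (epoxide C–CH3), C10, C6.
2. Enabling feature: the oxygen-bearing carbons C1 and C8 are 1,5-related across C7–C6–C5, and C1–C2–C3–C4–C5 is a five-carbon chain that a C1–C5 bond closes to a cyclopentanone. A 1,5-diketone beside a ring enlarged by two carbons (C6, C7) is what a de Mayo sequence leaves.
3. Cuts: the C1–O ester and the epoxide (back to a C1,C8-diketone); then C5–C6 and C1–C7 with C1–C5 restored (retro-de Mayo) to a 2-acylcyclopentanone; then C5–C8 (aldol, oxidation), C6=C7 (cross-metathesis) and C9–C10 (auxiliary allylation).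
4. Forward: the cyclopentanone first, the acyl chain joined at C5–C8, then light closes the five-membered ring (C5–C6) and a cyclobutane (C1–C7), and retro-aldol cleavage of C1–C5 enlarges the cyclopentanone to the seven-membered ring.
5. Stereochemistry: C3 from asymmetric conjugate borylation; C6 from the auxiliary-derived C9 methyl centre in the photocyclisation; C5 and C7 by equilibration next to the ketones; C1 by chelation-controlled reduction; C8/C9 by hydroxyl-directed epoxidation.

Key step: step 9

Remark 1: in step 1 the ligand antipode is taken as the one that gives the (S)-boronate 2 (hence (R)-3); the sense would be checked on 3 before going on.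
Remark 2: the C9 methyl group is taken to sit pseudo-equatorial when the five-membered ring closes (cis to the C6–C7 bond), which calls for the (2S)-acyl unit and therefore the (R)-configured oxazolidinone.

Step 1
Reactants: 1 3-methylcyclopent-2-en-1-one
Product: 3 (R)-3-hydroxy-3-methylcyclopentan-1-one, via boronate 2 (not isolated)
Conditions: B2pin2, [Cu(CH3CN)4]PF6 (10 mol %), (S,S)-QuinoxP* (12 mol %), LiOt-Bu (15 mol %), DMSO, rt; then NaBO3·4H2O, THF/H2O, rt
Reagents that add atoms: bis(pinacolato)diboron CC1(C)OB(OC1(C)C)B1OC(C)(C)C(C)(C)O1 (boron of 2); sodium perborate [Na+].[Na+].O[B-]1(O)OO[B-](O)(O)OO1 (oxygen of 3)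
Why: Copper-catalysed enantioselective conjugate borylation of a β-substituted cyclic enone, in which the chiral bisphosphine complex of monovalent copper delivers boron to one face of C3 and sets this centre, followed by perborate oxidation of the C–B bond with retention under conditions mild enough to spare the dehydration-prone β-hydroxy ketone.

Step 2
Reactants: 3 (R)-3-hydroxy-3-methylcyclopentan-1-one
Product: 4 (R)-3-methyl-3-(triethylsilyloxy)cyclopentan-1-one
Conditions: Et3SiOTf, 2,6-lutidine, CH2Cl2, −78 to 0 °C
Reagents that add atoms: triethylsilyl trifluoromethanesulfonate CC[Si](CC)(CC)OS(=O)(=O)C(F)(F)F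
Why: Silylation of a tertiary alcohol with a silyl triflate and a hindered pyridine base, which blocks retro-aldol opening and dehydration of the β-hydroxy ketone in the basic steps that follow.

Step 3
Reactants: 5 (R)-4-benzyl-3-propionyloxazolidin-2-one; 6 allyl bromide
Product: 7 (R)-4-benzyl-3-[(2S)-2-methylpent-4-enoyl]oxazolidin-2-one
Conditions: NaN(SiMe3)2, THF, −78 °C; then 6, −78 to −45 °C
Reagents that add atoms: none
Why: Evans asymmetric alkylation, in which the chelated Z sodium enolate is allylated on the face away from the benzyl group and so sets the (S) methyl-bearing centre that becomes C9.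

Step 4
Reactants: 7 (R)-4-benzyl-3-[(2S)-2-methylpent-4-enoyl]oxazolidin-2-one; 8 3-methylbut-1-ene
Product: 9 (R)-4-benzyl-3-[(2S,4E)-2,6-dimethylhept-4-enoyl]oxazolidin-2-one
Conditions: second-generation Grubbs catalyst (3 mol %), 8 (10 equiv), CH2Cl2, 40 °C, sealed vessel
Reagents that add atoms: none
Why: Olefin cross-metathesis of a terminal alkene with an excess of a volatile, allylically branched partner, driven by loss of ethylene and biased to the E alkene by the isopropyl group; a little Z isomer is tolerable because C7 is equilibrated after step 9.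

Step 5
Reactants: 9 (R)-4-benzyl-3-[(2S,4E)-2,6-dimethylhept-4-enoyl]oxazolidin-2-one
Product: 10 (2S,4E)-2,6-dimethylhept-4-en-1-ol
Conditions: LiBH4, MeOH (1 equiv), Et2O, 0 °C
Reagents that add atoms: none
Why: Reductive cleavage of the N-acyloxazolidinone by hydride attack at the exocyclic carbonyl, which releases the primary alcohol without touching the α-centre or the alkene and returns the auxiliary.

Step 6
Reactants: 10 (2S,4E)-2,6-dimethylhept-4-en-1-ol
Product: 11 (2S,4E)-2,6-dimethylhept-4-enal
Conditions: Dess–Martin periodinane, NaHCO3, CH2Cl2, 0 °C to rt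
Reagents that add atoms: none
Why: Dess–Martin oxidation under buffered, non-basic conditions should give the α-branched aldehyde without epimerisation, and it is used at once.

Step 7
Reactants: 4 (R)-3-methyl-3-(triethylsilyloxy)cyclopentan-1-one; 11 (2S,4E)-2,6-dimethylhept-4-enal
Product: 12 aldol adduct (4R)-2-[(2S,4E)-1-hydroxy-2,6-dimethylhept-4-en-1-yl]-4-methyl-4-(triethylsilyloxy)cyclopentan-1-one
Conditions: LiN(i-Pr)2, THF, −78 °C (4 added to the base); then 11, −78 °C; AcOH quench
Reagents that add atoms: none
Why: Directed aldol addition of the kinetic lithium enolate, formed at the methylene remote from the quaternary carbon, which joins C5 to C8; the two new centres are erased in step 8 (oxidation and enolisation), so their configuration does not matter.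

Step 8
Reactants: 12 aldol adduct
Product: 13 (4R)-2-[(2S,4E)-2,6-dimethylhept-4-enoyl]-4-methyl-4-(triethylsilyloxy)cyclopentan-1-one as its ring enol
Conditions: Dess–Martin periodinane, NaHCO3, CH2Cl2, rt
Reagents that add atoms: none
Why: Dess–Martin oxidation of a β-hydroxy ketone to the β-diketone, which stops at this stage and, being non-basic, should leave the C9 methyl centre intact; the product rests as the hydrogen-bonded enol.

Step 9
Reactants: 13 ring enol of the 2-acylcyclopentanone
Product: 15 (3R,5S,6R,7S,9S) trans-fused C1/C8 diketone bearing the C3 triethylsilyl ether, via cyclobutanol 14 (not isolated)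
Conditions: hν (medium-pressure Hg lamp, Pyrex filter, λ > 300 nm), degassed cyclohexane (5 mM), rt; then DBU (0.2 equiv), CH2Cl2, rt
Reagents that add atoms: none
Why: Intramolecular de Mayo reaction (enol–alkene [2+2] photocycloaddition, then retro-aldol cleavage): the triplet of the hydrogen-bonded ring enol, a β-hydroxy enone, bonds C5 to C6 in a 5-exo closure that forms the five-membered ring C5–C8–C9–C10–C6, and the 1,4-biradical then collapses by C1–C7 bonding to the cyclobutane in the fused bicyclo[3.2.0] mode. Cyclobutanol 14 is a strained β-hydroxy ketone towards C8, and its hydrogen-bonded hydroxyl triggers retro-aldol cleavage of C1–C5, so the seven-membered ring arises by two-carbon enlargement of the cyclopentanone and not by a direct seven-ring closure. C6 is the one centre that has to be set kinetically: in the chelated enol C9 lies syn to C4, the C9 methyl should therefore take the pseudo-equatorial site of the forming ring, cis to the C6–C7 bond as in closures of 3-substituted 5-hexenyl radicals, and the (9S) centre is translated into (6R). C7 follows from the E alkene and C5 from ketonisation of the C5=C8 enol, but both lie α to a ketone and DBU should bring them, with C9, to the all-equatorial trans-fused arrangement (H5 trans to H6, isopropyl trans to C10). The selectivity needed is fused over crossed closure and reaction of the enol rather than of the product; the three-atom tether C8–C9–C10 (rule of five, first bond C5–C6) and light above 300 nm, which the saturated diketone hardly absorbs, should secure it.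

Step 10
Reactants: 15 trans-fused diketone with C3 triethylsilyl ether
Product: 16 (3R,5S,6R,7S,9S) C3-hydroxy diketone
Conditions: HF·pyridine, pyridine, THF, 0 °C to rt
Reagents that add atoms: none
Why: Fluoride cleavage of the tertiary silyl ether under buffered acidic conditions, which avoid the alkoxide that could open the β-hydroxy ketone by retro-aldol reaction.

Step 11
Reactants: 16 C3-hydroxy diketone
Product: 17 (1R,3R,5S,6S,7S,9S) 1,3-cis diol with the C8 ketone intact
Conditions: Et2BOMe, THF/MeOH (4:1), rt then −78 °C; NaBH4, −78 °C; AcOH; repeated evaporation from MeOH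
Reagents that add atoms: none
Why: Narasaka–Prasad reduction, in which the diethylboron chelate between the C3 oxygen and the C1 carbonyl activates only this ketone and covers one of its faces, so that borohydride attacks from the face away from the C3 oxygen and the C7 isopropyl group and gives the C1 hydroxyl cis to both, while the unchelated, doubly α-branched C8 ketone should react far more slowly at −78 °C.

Step 12
Reactants: 17 1,3-cis diol; 18 3-(benzyloxy)-4-methoxybenzoic acid
Product: 19 C1 3-(benzyloxy)-4-methoxybenzoate
Conditions: DCC, DMAP, CH2Cl2, rt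
Reagents that add atoms: none
Why: Steglich esterification (carbodiimide activation, acyl transfer by DMAP), which acylates only the secondary C1 hydroxyl with retention because the tertiary C3 hydroxyl is too hindered.

Step 13
Reactants: 19 C1 aroyl ester with free C3 hydroxyl
Product: 20 C3 trimethylsilyl ether of 19
Conditions: N-(trimethylsilyl)imidazole, CH2Cl2, rt
Reagents that add atoms: N-(trimethylsilyl)imidazole C[Si](C)(C)n1ccnc1
Why: Silylation of the tertiary alcohol with a neutral, powerful silyl donor that does not enolise the ketone, so that no alkoxide can form and shift the neighbouring ester in the strongly basic next step.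

Step 14
Reactants: 20 C3 trimethylsilyl ether
Product: 21 C8=C9 enol triflate
Conditions: KN(SiMe3)2, THF, −78 °C; then PhNTf2, −78 to −20 °C
Reagents that add atoms: N-phenylbis(trifluoromethanesulfonimide) O=S(=O)(N(c1ccccc1)S(=O)(=O)C(F)(F)F)C(F)(F)F
Why: Kinetic enolate formation and O-sulfonylation (enol triflate synthesis), in which the hindered base should remove the more accessible C9 methine hydrogen beside the methyl group rather than the ring-fusion hydrogen at C5, so that the now superfluous C9 centre disappears and C5 keeps its configuration.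

Step 15
Reactants: 21 C8=C9 enol triflate
Product: 23 C8=C9 alkene with free C3 hydroxyl, via trimethylsilyl ether 22 (not isolated)
Conditions: Pd(OAc)2 (5 mol %), PPh3 (10 mol %), HCO2H, n-Bu3N, DMF, 60 °C; then citric acid, MeOH, rt
Reagents that add atoms: none
Why: Palladium-catalysed formate reduction of an enol triflate (oxidative addition to zerovalent palladium, formate-for-triflate exchange with loss of CO2, reductive elimination), which gives the trisubstituted alkene without touching the benzyl ether or the ester, followed by mild acid methanolysis of the labile tertiary trimethylsilyl ether.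

Step 16
Reactants: 23 C8=C9 alkene with free C3 hydroxyl
Product: 24 (1R,3R,5S,6R,7S,8S,9R) C8–C9 epoxide with the benzyl-protected phenol
Conditions: VO(acac)2 (5 mol %), t-BuOOH (in decane), CH2Cl2, 0 °C to rt
Reagents that add atoms: tert-butyl hydroperoxide CC(C)(C)OO
Why: Hydroxyl-directed epoxidation, in which the vanadium alkoxide of the bishomoallylic C3 hydroxyl delivers the peroxide oxygen to the alkene face on its own side (the face of H6, opposite H5) and so sets C8 and C9; this hydroxyl cannot open the epoxide from the rear.

Step 17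
Reactants: 24 benzyl-protected epoxide
Product: 25 target compound CNP0106636.1
Conditions: H2 (1 atm), Pd/C (10 %), EtOAc, rt
Reagents that add atoms: none
Why: Hydrogenolysis of the aryl benzyl ether under neutral conditions, which should leave the trisubstituted epoxide, the ester and the tertiary alcohol untouched.

**Compound list**
1 | 3-methylcyclopent-2-en-1-one | CC1=CC(=O)CC1 | starting material
2 | (S)-3-methyl-3-(4,4,5,5-tetramethyl-1,3,2-dioxaborolan-2-yl)cyclopentan-1-one | O=C1C[C@](C)(B2OC(C)(C)C(C)(C)O2)CC1 | intermediate (not isolated)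
3 | (R)-3-hydroxy-3-methylcyclopentan-1-one | O=C1C[C@](C)(O)CC1 | intermediate
4 | (R)-3-methyl-3-(triethylsilyloxy)cyclopentan-1-one | O=C1C[C@](C)(O[Si](CC)(CC)CC)CC1 | intermediate
5 | (R)-4-benzyl-3-propionyloxazolidin-2-one | CCC(=O)N1[C@H](Cc2ccccc2)COC1=O | starting material
6 | allyl bromide (3-bromoprop-1-ene) | C=CCBr | starting material
7 | (R)-4-benzyl-3-[(2S)-2-methylpent-4-enoyl]oxazolidin-2-one | C=CC[C@H](C)C(=O)N1[C@H](Cc2ccccc2)COC1=O | intermediate
8 | 3-methylbut-1-ene | C=CC(C)C | starting material
9 | (R)-4-benzyl-3-[(2S,4E)-2,6-dimethylhept-4-enoyl]oxazolidin-2-one | CC(C)/C=C/C[C@H](C)C(=O)N1[C@H](Cc2ccccc2)COC1=O | intermediate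
10 | (2S,4E)-2,6-dimethylhept-4-en-1-ol | CC(C)/C=C/C[C@H](C)CO | intermediate
11 | (2S,4E)-2,6-dimethylhept-4-enal | CC(C)/C=C/C[C@H](C)C=O | intermediate
12 | (4R)-2-[(2S,4E)-1-hydroxy-2,6-dimethylhept-4-en-1-yl]-4-methyl-4-(triethylsilyloxy)cyclopentan-1-one (aldol adduct; epimer mixture at ring C2 and at the carbinol carbon) | O=C1C[C@](C)(O[Si](CC)(CC)CC)CC1C(O)[C@@H](C)C/C=C/C(C)C | intermediate
13 | (4R)-2-[(2S,4E)-2,6-dimethylhept-4-enoyl]-4-methyl-4-(triethylsilyloxy)cyclopentan-1-one, drawn as its hydrogen-bonded ring enol (C1–OH, C1=C5) | OC1=C(C(=O)[C@@H](C)C/C=C/C(C)C)C[C@@](C)(O[Si](CC)(CC)CC)C1 | intermediate (key-step precursor)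
14 | tricyclic cyclobutanol (1R,3R,5S,6S,7S,9S): cyclopentane C1–C5, cyclobutane C1/C5/C6/C7, cyclopentanone C5/C8/C9/C10/C6; C1–OH and C8=O on the same face of the cyclobutane | O[C@@]12C[C@](C)(O[Si](CC)(CC)CC)C[C@]1(C(=O)[C@@H](C)C3)[C@@H]3[C@@H]2C(C)C | intermediate (not isolated)
15 | (3R,5S,6R,7S,9S) trans-fused bicyclo[5.3.0]decane-1,8-dione (numbering of the plan): C3 methyl and triethylsilyloxy, C7 isopropyl, C9 methyl | O=C1C[C@](C)(O[Si](CC)(CC)CC)C[C@H]2[C@@H](C[C@H](C)C2=O)[C@@H]1C(C)C | intermediate (key-step product)
16 | (3R,5S,6R,7S,9S) C3-hydroxy diketone | O=C1C[C@](C)(O)C[C@H]2[C@@H](C[C@H](C)C2=O)[C@@H]1C(C)C | intermediate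
17 | (1R,3R,5S,6S,7S,9S) 1,3-cis diol, C8 ketone (C1–OH cis to C3–OH and to isopropyl) | O[C@@H]1C[C@](C)(O)C[C@H]2[C@@H](C[C@H](C)C2=O)[C@@H]1C(C)C | intermediate
18 | 3-(benzyloxy)-4-methoxybenzoic acid | COc1ccc(C(=O)O)cc1OCc1ccccc1 | starting material
19 | C1 3-(benzyloxy)-4-methoxybenzoate of 17 (C3–OH free, C8 ketone) | COc1ccc(C(=O)O[C@@H]2C[C@](C)(O)C[C@H]3[C@@H](C[C@H](C)C3=O)[C@@H]2C(C)C)cc1OCc1ccccc1 | intermediate
20 | C3 trimethylsilyl ether of 19 | COc1ccc(C(=O)O[C@@H]2C[C@](C)(O[Si](C)(C)C)C[C@H]3[C@@H](C[C@H](C)C3=O)[C@@H]2C(C)C)cc1OCc1ccccc1 | intermediate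
21 | (1R,3R,5S,6S,7S) C8=C9 enol triflate (C8–OTf, C9–CH3) | COc1ccc(C(=O)O[C@@H]2C[C@](C)(O[Si](C)(C)C)C[C@H]3[C@@H](CC(C)=C3OS(=O)(=O)C(F)(F)F)[C@@H]2C(C)C)cc1OCc1ccccc1 | intermediate
22 | (1R,3R,5S,6R,7S) C8=C9 alkene, C3 trimethylsilyl ether | COc1ccc(C(=O)O[C@@H]2C[C@](C)(O[Si](C)(C)C)C[C@H]3[C@@H](CC(C)=C3)[C@@H]2C(C)C)cc1OCc1ccccc1 | intermediate (not isolated)
23 | (1R,3R,5S,6R,7S) C8=C9 alkene, C3–OH free | COc1ccc(C(=O)O[C@@H]2C[C@](C)(O)C[C@H]3[C@@H](CC(C)=C3)[C@@H]2C(C)C)cc1OCc1ccccc1 | intermediate
24 | (1R,3R,5S,6R,7S,8S,9R) C8–C9 epoxide, phenol as benzyl ether | COc1ccc(C(=O)O[C@@H]2C[C@](C)(O)C[C@H]3[C@@H](C[C@@]4(C)O[C@@H]34)[C@@H]2C(C)C)cc1OCc1ccccc1 | intermediate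
25 | CNP0106636.1, (1R,3R,5S,6R,7S,8S,9R) epoxy alcohol 3-hydroxy-4-methoxybenzoate | COc1ccc(C(=O)O[C@@H]2C[C@](C)(O)C[C@H]3[C@@H](C[C@@]4(C)O[C@@H]34)[C@@H]2C(C)C)cc1O | target

**Step count**
Total: 17 steps. Longest linear sequence: 15 steps (steps 3 to 17).

**Steps most likely to fail**

Step 9. The excited enol chelate may leak into the crossed closure through its exocyclic-enol tautomer (C7 bonding to C8). The C9 methyl group may also discriminate the two faces too weakly, or the diketone may be photolysed further on long irradiation. The fallback sets out from 13 and comes back at 15. Compound 13 is O-acylated at the ring-enol oxygen (benzyl chloroformate, pyridine, CH2Cl2, 0 °C), as expected for an α-branched 2-acylcyclopentanone, to give the enol benzyl carbonate F1, in which the ring-enol chromophore is locked. Irradiation (Pyrex, cyclohexane) should give the cyclobutyl benzyl carbonate F2, a stable compound that can be purified and on which C6 epimers can be separated; because F1 is not chelated, the sense of induction at C6 would be checked again here. Hydrogenolysis (H2, Pd/C, EtOAc, which spares the triethylsilyl ether) unmasks cyclobutanol 14, which fragments, and DBU then gives 15.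

Step 14. The base may also remove the ring-fusion hydrogen at C5, which would give the C5=C8 triflate and destroy the C5 centre. The fallback sets out from 20 and comes back at 22. NaBH4 (THF/EtOH, 0 °C) should reduce C8 by hydride attack on the face of H5, the other face carrying the axial H6 and H9, to give the C8 alcohol F4 with the hydroxyl cis to H9 and trans to H5. Burgess reagent (benzene, 50 °C) then eliminates by a syn pathway that can only use H9 and gives alkene 22, which the acidic methanol treatment of step 15 turns into 23.

Step 11. Borohydride may also reduce the unchelated C8 ketone, or the tertiary alcohol may chelate incompletely so that C1 epimers form. The fallback sets out from 16 and comes back at 19. Me4NBH(OAc)3 (MeCN/AcOH, −20 °C; Evans–Saksena reduction) reduces only the ketone that carries the β-hydroxyl, by intramolecular hydride delivery, and should give the 1,3-trans diol F3. Mitsunobu esterification of F3 with acid 18 (PPh3, diisopropyl azodicarboxylate, toluene, 0 °C to rt) inverts C1 and gives 19 directly.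

**Further compounds**
F1 | step 9 | enol benzyl carbonate of 13 (benzyl carbonate on the ring-enol oxygen at C1) | O=C(OCc1ccccc1)OC1=C(C(=O)[C@@H](C)C/C=C/C(C)C)C[C@@](C)(O[Si](CC)(CC)CC)C1
F2 | step 9 | cyclobutyl benzyl carbonate (benzyl carbonate of cyclobutanol 14) | O=C(OCc1ccccc1)O[C@@]12C[C@](C)(O[Si](CC)(CC)CC)C[C@]1(C(=O)[C@@H](C)C3)[C@@H]3[C@@H]2C(C)C
F3 | step 11 | 1,3-trans diol, C1 epimer of 17 | O[C@H]1C[C@](C)(O)C[C@H]2[C@@H](C[C@H](C)C2=O)[C@@H]1C(C)C
F4 | step 14 | C8 alcohol from 20 (hydroxyl cis to H9, trans to H5) | COc1ccc(C(=O)O[C@@H]2C[C@](C)(O[Si](C)(C)C)C[C@H]3[C@@H](C[C@H](C)[C@H]3O)[C@@H]2C(C)C)cc1OCc1ccccc1
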